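**Assumptions:** The 2-aminoimidazole NH2 groups are carried as acetamides through the key step and removed last. The target's stereocentre is (S) by CIP analysis of the given SMILES; the imidazole bearing the vinyl side chain outranks the other imidazole, which outranks CH2.

## Retrosynthetic overview
- Target ⇒ base-mediated deacetylation of the bis-acetamide 13.
- 13 ⇒ **key step:** chiral-phosphoric-acid-catalysed head-to-side-chain dimerisation of N-acetyloroidin 11. The alkenylimidazole of one monomer is protonated at Cβ to give an azafulvenium ion, which loses imidazole aromaticity. Its Cα is attacked by C5–H of a second monomer, which breaks the symmetry of the identical pair and sets the single stereocentre.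
- 11 ⇒ Little–Webber 2-acetamidoimidazole synthesis from α'-bromoenone 9 and N-acetylguanidine.
- 9 ⇒ α'-bromination of enone 8, which comes from cross-metathesis of allyl amide 6 with methyl vinyl ketone. 6 comes from allylamine and the dibromotrichloroacetylpyrrole made from pyrrole.
- The pyrrole rings come directly from pyrrole. The only ring formed later is the imidazole, in step 6, so the rings are made in the order pyrrole (step 1), imidazole (step 6).

## Route

**Step 1**
Reactants: 1 pyrrole; 2 trichloroacetyl chloride
Product: 3 2-(trichloroacetyl)pyrrole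
Conditions: Et2O, 0 °C → rt, 3 h; aq. K2CO3 work-up
Reagents that add atoms: trichloroacetyl chloride (2), ClC(=O)C(Cl)(Cl)Cl
Why: Friedel–Crafts C2-acylation of pyrrole, which needs no Lewis acid.

**Step 2**
Reactants: 3
Product: 4 4,5-dibromo-2-(trichloroacetyl)pyrrole
Conditions: Br2 (2.0 equiv), AcOH, rt
Reagents that add atoms: bromine, BrBr
Why: electrophilic bromination of the 2-acylpyrrole goes to C4 and then C5, the positions open to substitution.

**Step 3**
Reactants: 4; 5 allylamine
Product: 6 N-allyl-4,5-dibromo-1H-pyrrole-2-carboxamide
Conditions: Et3N, DMF, rt, 12 h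
Reagents that add atoms: allylamine (5), C=CCN
Why: the trichloroacetylpyrrole acts as an acyl donor (haloform-type amidation, CCl3⁻/CHCl3 leaving group), so no coupling reagent is needed.

**Step 4**
Reactants: 6; 7 methyl vinyl ketone
Product: 8 (E)-4,5-dibromo-N-(4-oxopent-2-en-1-yl)-1H-pyrrole-2-carboxamide
Conditions: Hoveyda–Grubbs II (5 mol %), CH2Cl2, 40 °C, 16 h
Reagents that add atoms: methyl vinyl ketone (7), C=CC(C)=O
Why: olefin cross-metathesis between a type-I allyl amide and a type-II enone; the E alkene is the thermodynamic product.

**Step 5**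
Reactants: 8
Product: 9 (E)-4,5-dibromo-N-(5-bromo-4-oxopent-2-en-1-yl)-1H-pyrrole-2-carboxamide
Conditions: TMSOTf (3.2 equiv), Et3N (3.5 equiv), CH2Cl2, 0 °C; then NBS (1.05 equiv), −78 → 0 °C; aq. NaHCO3 work-up
Reagents that add atoms: NBS, O=C1CCC(=O)N1Br
Why: TMSOTf/Et3N gives the kinetic silyl enol ether on the methyl side and transiently silylates the amide and pyrrole N–H groups. NBS brominates the terminal CH2 of the silyl enol ether, and aqueous work-up removes all silyl groups (α'-bromination via silyl enol ether).

**Step 6**
Reactants: 9; 10 N-acetylguanidine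
Product: 11 (E)-N-[3-(2-acetamido-1H-imidazol-4-yl)allyl]-4,5-dibromo-1H-pyrrole-2-carboxamide (N-acetyloroidin)
Conditions: DMF, rt → 50 °C, 16 h
Reagents that add atoms: N-acetylguanidine (10), CC(=O)NC(N)=N
Why: Little–Webber condensation; the guanidine N alkylates the CH2Br, then cyclodehydration onto the ketone gives the 4-alkenyl-2-acetamidoimidazole. The acetyl group lowers the basicity of the aminoimidazole so the next step can be acid-catalysed.

**Step 7 (key step)**
Reactants: 11 N-acetyloroidin (two molecules: one as alkene acceptor, one as C-nucleophile); 12 chiral BINOL-derived phosphoric acid, 3,3'-bis(2,4,6-triisopropylphenyl) (TRIP-type) catalyst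
Product: 13 (S)-bis-N-acetyl dimer
Conditions: 12 (15 mol %), 4 Å MS, PhCF3/HFIP 9:1 (0.05 M), 40 °C, 48 h, stopped at ~60% conversion with recovered 11 recycled
Reagents that add atoms: none (the dimerisation is an atom-economic alkene hydroarylation)
Why: Proposed new method: the 4-alkenylimidazole is a vinylogous enamine (N1 lone pair → C5=C4 → Cα), so the chiral phosphoric acid protonates Cβ to give a transient azafulvenium phosphate ion pair, which breaks the imidazole aromaticity. Cα of this cation is attacked by C5–H of a second monomer, the only free ring C–H, which makes the regiochemistry unambiguous. The nucleophile's NH/NHAc binds the P=O, and the 3,3'-aryl groups shield one face to give the (S) stereocentre. The closest known chemistry is phosphoric-acid-catalysed Friedel–Crafts additions to alkylideneindoleninium ions generated from 3-vinylindoles. The C4-alkenyl chain of the nucleophile is not protonated under these conditions and keeps its E geometry. The catalyst antipode that gives (S)-13 is assumed to be (S)-12; if (R) product results, (R)-12 is used.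

**Step 8**
Reactants: 13
Product: 14 target, (S)-bis(2-aminoimidazole) bis(4,5-dibromopyrrole-2-carboxamide)
Conditions: K2CO3 (5 equiv), MeOH/H2O 4:1, 60 °C, 6 h; then RP-HPLC
Reagents that add atoms: none (water hydrolyses the N-acetyl groups and only leaves as acetate)
Why: an acetyl on a 2-aminoimidazole behaves like an acylguanidine and is cleaved by mild base (amide hydrolysis). Acid is avoided because it could reverse the hydroarylation or protonate the alkene. The bromopyrrole carboxamides, the aryl bromides and the E alkene are untouched. The diarylmethine stereocentre has no acidic α-H to racemise through.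

## Compound list
1 | pyrrole | c1cc[nH]c1 | starting material
2 | trichloroacetyl chloride | ClC(=O)C(Cl)(Cl)Cl | starting material
3 | 2-(trichloroacetyl)pyrrole | O=C(c1ccc[nH]1)C(Cl)(Cl)Cl | intermediate
4 | 4,5-dibromo-2-(trichloroacetyl)pyrrole | O=C(c1cc(Br)c(Br)[nH]1)C(Cl)(Cl)Cl | intermediate
5 | allylamine | C=CCN | starting material
6 | N-allyl-4,5-dibromo-1H-pyrrole-2-carboxamide | C=CCNC(=O)c1cc(Br)c(Br)[nH]1 | intermediate
7 | methyl vinyl ketone | C=CC(C)=O | starting material
8 | (E)-4,5-dibromo-N-(4-oxopent-2-en-1-yl)-1H-pyrrole-2-carboxamide | CC(=O)/C=C/CNC(=O)c1cc(Br)c(Br)[nH]1 | intermediate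
9 | (E)-4,5-dibromo-N-(5-bromo-4-oxopent-2-en-1-yl)-1H-pyrrole-2-carboxamide | BrCC(=O)/C=C/CNC(=O)c1cc(Br)c(Br)[nH]1 | intermediate
10 | N-acetylguanidine | CC(=O)NC(N)=N | starting material
11 | N-acetyloroidin | CC(=O)Nc1ncc(/C=C/CNC(=O)c2cc(Br)c(Br)[nH]2)[nH]1 | intermediate
12 | (S)-3,3'-bis(2,4,6-triisopropylphenyl)-BINOL phosphoric acid (axial (S) given by name; SMILES shown without axial stereo) | O=P1(O)Oc2c(-c3c(C(C)C)cc(C(C)C)cc3C(C)C)cc3ccccc3c2-c2c(O1)c(-c1c(C(C)C)cc(C(C)C)cc1C(C)C)cc1ccccc21 | starting material (catalyst)
13 | (S)-bis-N-acetyl dimer | CC(=O)Nc1ncc([C@H](CCNC(=O)c2cc(Br)c(Br)[nH]2)c2[nH]c(NC(C)=O)nc2/C=C/CNC(=O)c2cc(Br)c(Br)[nH]2)[nH]1 | intermediate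
14 | target, CID11411715 | Nc1ncc([C@H](CCNC(=O)c2cc(Br)c(Br)[nH]2)c2[nH]c(N)nc2/C=C/CNC(=O)c2cc(Br)c(Br)[nH]2)[nH]1 | target

## Totals
Total steps: 8. Longest linear sequence: 8 (pyrrole → 3 → 4 → 6 → 8 → 9 → 11 → 13 → 14).

## Three steps most likely to fail
1. **Step 7 (dimerisation).**
   - Risks: the aminoimidazole buffers the acid, the product alkene can oligomerise, and the ee may be modest.
   - Fallback: make racemic 13 with TFA/HFIP, then resolve by preparative chiral-phase SFC/HPLC and carry the (S) enantiomer into step 8.
2. **Step 5 (α'-bromination).**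
   - Risks: the acidic amide and pyrrole N–H groups, thermodynamic (γ-side) silyl dienol ether formation, or bromination of the alkene or pyrrole C3.
   - Fallback: build the bromoketone from (E)-4-(acylamino)but-2-enoic acid by mixed anhydride, then TMSCHN2 to the diazoketone, then HBr. This avoids enol chemistry on the enone.
3. **Step 6 (bromoenone + N-acetylguanidine).**
   - Risks: Michael addition and pyrimidine formation compete with SN2 at the CH2Br.
   - Fallback: condense 9 with 2-aminopyrimidine to give the imidazo[1,2-a]pyrimidine, then cleave with hydrazine to the free 2-aminoimidazole. Re-acetylate to give 11 before step 7.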